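| setting | west | south | north-east | delta | theta | beta | alpha |
|---|---|---|---|---|---|---|---|
| substrate | 0.27 M | 0.18 M | 0.41 M | 0.27 M | 0.27 M | 0.27 M (fed, over 4.00 h) | 0.27 M |
| reagent | 0.324 M | 0.324 M | 0.324 M | 0.324 M | 0.324 M | 0.324 M | 0.324 M |
| remark | run made earlier | run made earlier | run made earlier | plug flow through a tube for 8.0 h, no back-mixing | one stirred flow tank at steady state, fed with the mixture as stated, mean residence time 8.0 h | all but substrate at the start; substrate goes in evenly over 4.00 h, the run ends at 8.0 h | a closed flask charged with all of it at once and left for 8.0 h |
| time |  |  |  | 8.0 h |  | 8.0 h | 8.0 h |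

| run | time / h | target / % | substrate / % |
|---|---|---|---|
| west | 0.417 | 9 | 71 |
| west | 0.667 | 14 | 65 |
| west | 1.00 | 14 | 57 |
| west | 2.00 | 18 | 44 |
| west | 3.00 | 20 | 39 |
| west | 5.00 | 23 | 32 |
| south | 0.500 | 12 | 66 |
| south | 0.833 | 15 | 53 |
| south | 1.33 | 15 | 42 |
| south | 2.50 | 23 | 31 |
| south | 4.00 | 24 | 19 |
| south | 6.00 | 31 | 17 |
| north-east | 1.00 | 10 | 66 |
| north-east | 2.00 | 14 | 55 |
| north-east | 3.00 | 16 | 52 |
| north-east | 4.00 | 14 | 50 |
| north-east | 5.00 | 14 | 47 |
| north-east | 6.00 | 19 | 45 |

(scatter of a reading: 1.5 percentage points)

* the set-up with the highest amount of target at the outlet or at the end, in percent of the substrate put in ("none" if the first two lie within 2 percentage points) (delta / theta / beta / alpha / none)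
* amount of target at the outlet or at the end, in percent of the substrate put in, delta
* amount of target at the outlet or at the end, in percent of the substrate put in, theta
* amount of target at the outlet or at the end, in percent of the substrate put in, beta
* amount of target at the outlet or at the end, in percent of the substrate put in, alpha

- the stated concentrations are those of everything mixed, before any reaction; amounts are the same in each set-up
- the feed brings no volume worth counting
- the earlier runs were made in a closed, stirred flask

More than 2 percentage points is the lead one set-up needs for a named winner, so turn the question round and ask what it would take to get one. Delta is a tube without back-mixing and alpha is a closed flask, so each slice of delta ages as alpha does, and the two should tie. If theta and beta end below them, the first two are that tie and the answer is "none". A winner therefore needs theta or beta to beat the pair by more than 2 points.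

The west run has alpha's charge in a closed flask, so its reading at 5.00 h lies on alpha's path. My own reckoning starts there. The share of lost substrate that has become target (the selectivity) reads:

share = 23% / (substrate lost, 68.0%) = 0.338

The hurdle share, the share a challenger must hold to beat that reading by the margin at the same substrate lost, is:

hurdle = (23% + 2 points) / 68.0% = 0.368

That is more than the west share. The south and north-east runs, with other substrate charges, read 0.373 and 0.345 at their last readings, one above the hurdle and one below it. The pair goes on past 5.00 h, which can raise the bar. I would say "none", without great confidence.

The forecast also says none, with delta 26%, theta 24%, beta 25% and alpha 26%: “Delta and alpha are the same batch history.”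

The steps behind the flask:

    substrate + 2 reagent → side product A (k = 9.71 M⁻² h⁻¹)
    substrate + reagent → target (k = 1.04 M⁻¹ h⁻¹)
    substrate + target → side product B (k = 0.359 M⁻¹ h⁻¹)

Delta and alpha each give 24.4%, beta 23.6% and theta 23.2%, so the answer is none. Theta has 36.6% substrate left, so you can now set its hurdle against alpha's result:

hurdle = (24.4% + 2 points) / 63.4% = 0.416

Theta held a share of 0.366, less than that hurdle.

The numbers in the tables come from a simulation for an exercise, and the scatter is random.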